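At the first reading, 1.3 min, Saturday's run holds 0.1299 M of J and Monday's run 0.0782 M, and their charges differ in G alone, 0.00240 M against 0.00160 M.

| flask | E | L | G | time |
|---|---|---|---|---|
| Monday's | 0.800 M | 2.00 M | 0.00160 M |  |
| Thursday's | 0.400 M | 1.60 M | 0.00160 M |  |
| Saturday's | 0.800 M | 2.00 M | 0.00240 M |  |
| Wednesday's | 0.800 M | 2.00 M | 0.00480 M | 23 min |

| run | time / min | [J] / M |
|---|---|---|
| Monday's run | 1.3 | 0.0782 |
| Monday's run | 4.0 | 0.2100 |
| Monday's run | 7.6 | 0.3169 |
| Monday's run | 12 | 0.4053 |
| Monday's run | 17 | 0.4613 |
| Monday's run | 23 | 0.5027 |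
| Thursday's run | 1.3 | 0.0302 |
| Thursday's run | 4.0 | 0.0882 |
| Thursday's run | 7.6 | 0.1376 |
| Thursday's run | 12 | 0.1786 |
| Thursday's run | 17 | 0.2114 |
| Thursday's run | 23 | 0.2287 |
| Saturday's run | 1.3 | 0.1299 |
| Saturday's run | 4.0 | 0.3062 |
| Saturday's run | 7.6 | 0.4518 |
| Saturday's run | 12 | 0.5506 |
| Saturday's run | 17 | 0.6104 |
| Saturday's run | 23 | 0.6552 |

(standard deviation of a reading: 0.002 M)

1. reaction order in [G] at the outset, round the charge of the Monday's run, defined at two percent of the E turned into J
2. the Thursday's run starts with 0.400 M less of E and of L than the Monday's run, and with no J. Compared where both hold the same amount of E, once fifteen percent of what the Thursday's run was charged with has turned into J, is the Thursday's run faster, slower or alike (within a tenth)?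
3. J in the Wednesday's run at 23 min, as a share of the E charged

- Overall: E + L -> J, with G as catalyst.
- Constant volume, constant temperature.
- An order is taken over about fifteen percent of the charge, up and down.

E and L are used one for one, so we can put each reading on a common scale. Monday's run has by 23 min taken 0.584 M⁻¹ of exposure, meaning the logarithm of the fraction of L left over the fraction of E left, divided by the excess of L over E. If the rate is first order in E and in L, the slope of exposure is the rate divided by both amounts, which is what the catalyst is doing at that moment.

At 1.3 min, Monday's run has 0.0525 M⁻¹ and Thursday's run 0.0495 M⁻¹, although Thursday's run has half the E, so the slope seems to follow the clock. The excess of L is 1.20 M in both runs, so equal E means equal L, and the rate ratio is the slope ratio. Thursday's run reaches the point asked between 1.3 min and 4.0 min, with slope 0.0410 M⁻¹ min⁻¹. Monday's run gets there near 17 min, with slope 0.0167 M⁻¹ min⁻¹. We read Thursday's run as faster, by a factor of 2.46.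

Saturday's exposure at 1.3 min is 1.75 times Monday's, which reads as an order in G of 1.38. For Wednesday's run we stretch Monday's exposure at each time by 4.53. The curve then starts at about 0.293 M min⁻¹ and passes half of E near 2.14 min. E is the limiting reagent, so J can level off no higher than 0.800 M. At 23 min the exposure is 2.65 M⁻¹, which leaves 0.0204 M of E, so our share is 97.5%.

The forecast gave 1.35, faster and 96.8%, saying “the scale factor is about 4.3”, where our own reckoning took 4.53 and gave a higher share.

The simulation gives 1.5, faster with a ratio of 2.4, and 95.8%.

    2 G ⇌ G2, settled at all times (1580 M⁻¹)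
    G + E + L → J + G (129.0 M⁻² min⁻¹)
    G → Ju (0.1368 min⁻¹)
    G + Rx → Ju

In Wednesday's run Rx took 8.93 × 10⁻⁴ M of G at once, leaving 0.00391 M, counted as G, shared between G and G2. Then G made J from E and L, with 0.0336 M of E still there at 23 min, and went over to Ju with a rate constant of 0.137 min⁻¹. Wednesday's share is an exposure of 2.24 M⁻¹, which is 3.84 times Monday's 0.584 M⁻¹, against the forecast's 4.3, and the share lies 1.00 percentage point below the forecast's. Saturday's run reached the exposure of half conversion, 0.392 M⁻¹, in 6.07 min, and Monday's run in 11.7 min.

The readings were generated by integration for an exercise; noise was put on by code.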